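**Strategy.** Lignan numbering is used (C7/C7' benzylic, C8/C8' ring fusion, C9/C9' oxymethylene). The furofuran is traced back to its 9,9'-dioxo form, a cis-fused bis-γ-lactone, and the two lactone C–O bonds (C7–O–C9' and C7'–O–C9) are then cut, which leaves an open dimethyl 2,3-diaroylsuccinate with allyl-protected phenols. The key step exploits that C8 and C8' of this precursor each lie between an aryl ketone (C7, C7') and an ester (C9, C9') and so epimerise freely: one asymmetric transfer hydrogenation should reduce both ketones, fix all four stereocentres and close both five-membered lactone rings across the shared C8–C8' bond. Allyl ethers are chosen so that no hydrogenolysis threatens the benzylic C–O bonds later.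

Key step: step 6

Assumption: RuCl[(S,S)-TsDPEN](p-cymene) (TsDPEN = the monoanion of N-tosyl-1,2-diphenylethane-1,2-diamine) is taken to give S carbinols from these aroyl groups, as it does from simple aryl alkyl ketones; if the sense proved opposite, the R,R complex would be used.

Step 1
Reactants: 1 acetovanillone
Product: 2 1-(4-allyloxy-3-methoxyphenyl)ethanone
Conditions: allyl bromide, K2CO3, acetone, reflux
Reagents that add atoms: allyl bromide, C=CCBr
Why: Williamson ether synthesis, the phenoxide displacing bromide from the unhindered allylic carbon.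

Step 2
Reactants: 2 1-(4-allyloxy-3-methoxyphenyl)ethanone; 3 dimethyl carbonate
Product: 4 methyl 3-(4-allyloxy-3-methoxyphenyl)-3-oxopropanoate
Conditions: NaH, THF, reflux; then cold aq. HCl
Reagents that add atoms: none
Why: Crossed Claisen condensation of the methyl ketone enolate with the non-enolisable carbonate, driven by irreversible deprotonation of the beta-keto ester that forms.

Step 3
Reactants: 4 methyl 3-(4-allyloxy-3-methoxyphenyl)-3-oxopropanoate; 5 methyl glyoxylate (freshly distilled, in excess)
Product: 6 dimethyl 2-(4-allyloxy-3-methoxybenzoyl)but-2-enedioate (E/Z mixture)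
Conditions: piperidine (cat.), AcOH (cat.), 4 Å molecular sieves, CH2Cl2, 0 °C to rt
Reagents that add atoms: none
Why: Knoevenagel condensation of the active methylene with the very electrophilic glyoxylate aldehyde, which joins C8 to C8'; the excess of aldehyde should keep a second keto ester from adding to the product alkene.

Step 4
Reactants: 7 3-hydroxy-4,5-dimethoxybenzaldehyde
Product: 8 3-allyloxy-4,5-dimethoxybenzaldehyde
Conditions: allyl bromide, K2CO3, DMF, 60 °C
Reagents that add atoms: allyl bromide, C=CCBr
Why: Williamson ether synthesis on the only free phenol.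

Step 5
Reactants: 6 dimethyl 2-(4-allyloxy-3-methoxybenzoyl)but-2-enedioate; 8 3-allyloxy-4,5-dimethoxybenzaldehyde
Product: 9 dimethyl 2-(4-allyloxy-3-methoxybenzoyl)-3-(3-allyloxy-4,5-dimethoxybenzoyl)butanedioate (stereolabile diastereomer mixture, used as such)
Conditions: 3-ethyl-5-(2-hydroxyethyl)-4-methylthiazolium bromide (20 mol %), Et3N, 1,4-dioxane, 70 °C, N2
Reagents that add atoms: none
Why: Stetter reaction, in which the thiazol-2-ylidene turns the aldehyde into an acyl anion equivalent that adds to the CH(CO2Me) terminus of the triply activated alkene, the only position that gives a beta-keto ester enolate, and so forms C7'–C8'; no stereocontrol is needed because C8 and C8' stay labile.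

Step 6
Reactants: 9 dimethyl 2-(4-allyloxy-3-methoxybenzoyl)-3-(3-allyloxy-4,5-dimethoxybenzoyl)butanedioate
Product: 11 (3S,3aS,6S,6aS)-3-(4-allyloxy-3-methoxyphenyl)-6-(3-allyloxy-4,5-dimethoxyphenyl)tetrahydro-1H,3H-furo[3,4-c]furan-1,4-dione (cis-fused dilactone with both aryl groups exo; 7S,8S,7'S,8'S), via diol diester 10 (not isolated)
Conditions: RuCl[(S,S)-TsDPEN](p-cymene) (5 mol %), HCO2H/Et3N (1:2), DMF, 25 °C; then AcOH, 50 °C, same flask
Reagents that add atoms: none
Why: Proposed new method: the ruthenium hydride formed from the catalyst and formate transfers hydride and the N–H proton to each aryl ketone through the outer-sphere six-membered transition state, while C8 and C8', each flanked by a ketone and an ester, keep epimerising through their enols in the amine-rich medium; the closest known reaction type is the asymmetric transfer hydrogenation of alpha-substituted beta-keto esters with dynamic kinetic resolution and in-flask lactonisation, which has not been shown twice within one 2,3-diaroylsuccinate. Each ring then closes by 5-exo-trig acyl substitution with loss of methanol, the C7 hydroxyl on the C9' ester and the C7' hydroxyl on the C9 ester. C7 and C7' are set S by the catalyst (reagent control, each aryl group lying against the eta-6 arene of the S,S complex as with simple aryl ketones), and C8 and C8' are set by the faster reduction of the epimer that leads to the syn hydroxy ester, after which they are no longer doubly activated and stay fixed. The step therefore needs S carbinols and a syn C7/C8 and C7'/C8' relation, which puts each aryl group trans to the neighbouring ring-fusion carbonyl and so exo on the cis-fused bicycle. The substrate secures this by its free C8/C8' epimerisation before reduction and by the fact that only the all-matched isomer can close both rings, so that isomers with one wrong centre stop at a monolactone and are removed by chromatography. Because two independent catalyst-controlled reductions are combined, most of the minor carbinol enantiomer should end in such diastereomers, which should raise the enantiomeric purity of 11.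

Step 7
Reactants: 11 (3S,3aS,6S,6aS)-dilactone
Product: 12 (1S,2R,3R,4S)-1-(4-allyloxy-3-methoxyphenyl)-4-(3-allyloxy-4,5-dimethoxyphenyl)-2,3-bis(hydroxymethyl)butane-1,4-diol
Conditions: LiAlH4, THF, 0 °C to rt; aq. potassium sodium tartrate
Reagents that add atoms: none
Why: Hydride reduction of both lactones to diols, in which hydride addition is much faster than enolisation, so that C8 and C8' keep their configuration and the C7–O and C7'–O bonds are not touched.

Step 8
Reactants: 12 (1S,2R,3R,4S)-tetraol
Product: 14 (1S,3aR,4S,6aR)-1-(4-allyloxy-3-methoxyphenyl)-4-(3-allyloxy-4,5-dimethoxyphenyl)tetrahydro-1H,3H-furo[3,4-c]furan, via bis-mesylate 13 (not isolated)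
Conditions: MsCl (2.2 equiv), pyridine, 0 °C to rt
Reagents that add atoms: none
Why: Selective sulfonylation of the two primary hydroxyls followed by a double intramolecular Williamson etherification (5-exo-tet), each benzylic hydroxyl displacing the mesylate on the distal CH2, so that C7 and C7' keep their configuration because their C–O bonds are never broken.

Step 9
Reactants: 14 (1S,3aR,4S,6aR)-bis-allyl furofuran
Product: 15 4-[(1S,3aR,4S,6aR)-4-(3-hydroxy-4,5-dimethoxyphenyl)tetrahydro-1H,3H-furo[3,4-c]furan-1-yl]-2-methoxyphenol (CNP0324902.1)
Conditions: Pd(PPh3)4 (5 mol %), morpholine, THF, rt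
Reagents that add atoms: none
Why: Tsuji–Trost type deallylation, in which zerovalent palladium ionises each aryl allyl ether to a pi-allyl complex that morpholine intercepts under neutral conditions that leave the benzylic ethers and all four stereocentres alone.

**Compound list**

1 | acetovanillone, 1-(4-hydroxy-3-methoxyphenyl)ethanone | CC(=O)c1ccc(O)c(OC)c1 | starting material
2 | 1-(4-allyloxy-3-methoxyphenyl)ethanone | CC(=O)c1ccc(OCC=C)c(OC)c1 | intermediate
3 | dimethyl carbonate | COC(=O)OC | starting material
4 | methyl 3-(4-allyloxy-3-methoxyphenyl)-3-oxopropanoate | COC(=O)CC(=O)c1ccc(OCC=C)c(OC)c1 | intermediate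
5 | methyl glyoxylate | COC(=O)C=O | starting material
6 | dimethyl 2-(4-allyloxy-3-methoxybenzoyl)but-2-enedioate (E/Z mixture) | COC(=O)C=C(C(=O)OC)C(=O)c1ccc(OCC=C)c(OC)c1 | intermediate
7 | 3-hydroxy-4,5-dimethoxybenzaldehyde | COc1cc(C=O)cc(O)c1OC | starting material
8 | 3-allyloxy-4,5-dimethoxybenzaldehyde | COc1cc(C=O)cc(OCC=C)c1OC | intermediate
9 | dimethyl 2-(4-allyloxy-3-methoxybenzoyl)-3-(3-allyloxy-4,5-dimethoxybenzoyl)butanedioate (stereolabile mixture) | COC(=O)C(C(=O)c1ccc(OCC=C)c(OC)c1)C(C(=O)OC)C(=O)c1cc(OCC=C)c(OC)c(OC)c1 | intermediate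
10 | dimethyl (2S,3S)-2-[(S)-(4-allyloxy-3-methoxyphenyl)(hydroxy)methyl]-3-[(S)-(3-allyloxy-4,5-dimethoxyphenyl)(hydroxy)methyl]butanedioate (not isolated) | COc1cc([C@@H](O)[C@@H](C(=O)OC)[C@H](C(=O)OC)[C@H](O)c2cc(OCC=C)c(OC)c(OC)c2)ccc1OCC=C | intermediate
11 | (3S,3aS,6S,6aS)-3-(4-allyloxy-3-methoxyphenyl)-6-(3-allyloxy-4,5-dimethoxyphenyl)tetrahydro-1H,3H-furo[3,4-c]furan-1,4-dione | COc1cc([C@H]2OC(=O)[C@H]3[C@@H]2C(=O)O[C@@H]3c2cc(OCC=C)c(OC)c(OC)c2)ccc1OCC=C | intermediate
12 | (1S,2R,3R,4S)-1-(4-allyloxy-3-methoxyphenyl)-4-(3-allyloxy-4,5-dimethoxyphenyl)-2,3-bis(hydroxymethyl)butane-1,4-diol | COc1cc([C@@H](O)[C@@H](CO)[C@H](CO)[C@H](O)c2cc(OCC=C)c(OC)c(OC)c2)ccc1OCC=C | intermediate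
13 | (1S,2R,3R,4S)-1-(4-allyloxy-3-methoxyphenyl)-4-(3-allyloxy-4,5-dimethoxyphenyl)-2,3-bis[(methylsulfonyloxy)methyl]butane-1,4-diol (not isolated) | COc1cc([C@@H](O)[C@@H](COS(C)(=O)=O)[C@H](COS(C)(=O)=O)[C@H](O)c2cc(OCC=C)c(OC)c(OC)c2)ccc1OCC=C | intermediate
14 | (1S,3aR,4S,6aR)-1-(4-allyloxy-3-methoxyphenyl)-4-(3-allyloxy-4,5-dimethoxyphenyl)tetrahydro-1H,3H-furo[3,4-c]furan | COc1cc([C@H]2OC[C@H]3[C@@H]2CO[C@@H]3c2cc(OCC=C)c(OC)c(OC)c2)ccc1OCC=C | intermediate
15 | 4-[(1S,3aR,4S,6aR)-4-(3-hydroxy-4,5-dimethoxyphenyl)tetrahydro-1H,3H-furo[3,4-c]furan-1-yl]-2-methoxyphenol | COc1cc([C@H]2OC[C@H]3[C@@H]2CO[C@@H]3c2cc(O)c(OC)c(OC)c2)ccc1O | target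

**Step count.** Total: 9 steps. Longest linear sequence: 8 steps (1, 2, 3, 5, 6, 7, 8, 9, from acetovanillone).

**Steps most likely to fail**

Step 6 (the step with the new method). The first carbinol may lactonise before the second ketone is reduced. The second hydride transfer would then take place on a keto lactone whose less hindered trans epimer should react preferentially, and the second ring could not close. Anti-selective reduction or stalling at the electron-rich ketones would have the same effect. The fallback uses known chemistry and sets out from 9. Chelation-controlled reduction of both beta-keto ester units with Zn(BH4)2 (Et2O/THF, −20 °C), which is known to give syn hydroxy esters from alpha-substituted beta-keto esters, should give the diol diester as a racemate, that is 10 together with the mirror-image diol diester F1, beside diastereomers from the other C8/C8' pairing. Pyridinium p-toluenesulfonate in CH2Cl2 should then close only the matched isomers to the racemic dilactone, that is 11 together with the mirror-image dilactone F2. This is separated from monolactones on silica and resolved by preparative chromatography on a chiral stationary phase, and the route is rejoined at 11.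

Step 5. Formation of the acyl anion equivalent from the electron-rich aldehyde may be slow, self-condensation of the aldehyde may compete, and the triply activated alkene may oligomerise under the basic conditions. The fallback sets out from 8 and uses 4 from step 2. Addition of the lithium enolate of methyl acetate (LiN(i-Pr)2, THF, −78 °C) should give the racemic hydroxy ester F3. Dess–Martin oxidation should give the keto ester F4, and N-chlorosuccinimide with catalytic Mg(ClO4)2 in ethyl acetate the chloro keto ester F5. C-alkylation of the sodium enolate of 4 (NaH, THF/DMF, 0 °C to rt) with F5 rejoins the route at 9. The chloride is preferred to the bromide because halogen transfer between the two enolates, which would scramble the partners, should be slower. This detour also makes step 3 unnecessary.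

Step 8. Ring closure between the two primary carbons after a single sulfonylation would divert material, and sulfonylation or ionisation at the electron-rich benzylic positions would erode the C7/C7' configuration. The fallback sets out from 11. Half-reduction of both lactones with i-Bu2AlH (CH2Cl2, −78 °C) should give the bis-lactol F6 as an anomer mixture. Ionic deoxygenation with Et3SiH and BF3·OEt2 (CH2Cl2, −78 °C) through the cyclic oxocarbenium ions breaks no bond at C7, C8, C8' or C7'. It rejoins the route at 14 and bypasses 12.

**Further compounds**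

F1 | step 6 | mirror-image diol diester, dimethyl (2R,3R)-2-[(R)-(4-allyloxy-3-methoxyphenyl)(hydroxy)methyl]-3-[(R)-(3-allyloxy-4,5-dimethoxyphenyl)(hydroxy)methyl]butanedioate | COc1cc([C@H](O)[C@H](C(=O)OC)[C@@H](C(=O)OC)[C@@H](O)c2cc(OCC=C)c(OC)c(OC)c2)ccc1OCC=C
F2 | step 6 | mirror-image dilactone, (3R,3aR,6R,6aR)-3-(4-allyloxy-3-methoxyphenyl)-6-(3-allyloxy-4,5-dimethoxyphenyl)tetrahydro-1H,3H-furo[3,4-c]furan-1,4-dione | COc1cc([C@@H]2OC(=O)[C@@H]3[C@H]2C(=O)O[C@H]3c2cc(OCC=C)c(OC)c(OC)c2)ccc1OCC=C
F3 | step 5 | methyl 3-(3-allyloxy-4,5-dimethoxyphenyl)-3-hydroxypropanoate (racemic) | COC(=O)CC(O)c1cc(OCC=C)c(OC)c(OC)c1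
F4 | step 5 | methyl 3-(3-allyloxy-4,5-dimethoxyphenyl)-3-oxopropanoate | COC(=O)CC(=O)c1cc(OCC=C)c(OC)c(OC)c1
F5 | step 5 | methyl 2-chloro-3-(3-allyloxy-4,5-dimethoxyphenyl)-3-oxopropanoate (racemic) | COC(=O)C(Cl)C(=O)c1cc(OCC=C)c(OC)c(OC)c1
F6 | step 8 | (3S,3aS,6S,6aS)-3-(4-allyloxy-3-methoxyphenyl)-6-(3-allyloxy-4,5-dimethoxyphenyl)tetrahydro-1H,3H-furo[3,4-c]furan-1,4-diol (bis-lactol, anomer mixture) | COc1cc([C@H]2OC(O)[C@H]3[C@@H]2C(O)O[C@@H]3c2cc(OCC=C)c(OC)c(OC)c2)ccc1OCC=C
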